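O1–C2(aryl)–C3(CH3)–C4(CH3)(OH)–C5(aryl) is the oxolane ring of the target: the C2 aryl, C3 methyl and C4 hydroxyl sit on one face, the C4 methyl and C5 aryl on the other. Read with C5 as a carbonyl, the chain O1–C2–C3–C4–C5 is a 3-hydroxy-4-methyl-5-aryl butenolide (an isotetronic acid); these atom labels are kept for all intermediates, whatever the locants in their systematic names.
Disconnections, backwards: three O–Si bonds; C5–aryl (arylzinc onto the C5 oxocarbenium ion of a sulfone made from the lactone); C4–CH3 (lactone enolate and CH3I); the two C–H bonds at C3/C4 (hydrogenation of the butenolide); then C2–C3 (aldol) and O1–C5 (lactonization) to silylated vanillin and 2-oxobutanoic acid.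
Rings: both benzene rings are purchased; the oxygen ring is the only ring made, closed in step 2 as a butenolide and carried to the end.
Stereochemistry is passed around the ring: catalyst sets C2, the C2 aryl steers C3 (hydrogenation), C2/C3 steer C4 (methylation), C2/C3/C4 steer C5 (arylation).
Key step: step 2

Assumption: the sense of induction of the amine catalyst is taken from the usual enamine/hydrogen-bond model (catalysts of the L-proline series attack the Re face of aryl aldehydes), so the D-proline-derived (R)-catalyst is specified to reach the (5R)-butenolide; should the sense prove opposite, the (S)-catalyst is used and nothing else changes.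

Step 1
Reactants: 1 vanillin
Product: 2 3-methoxy-4-(triisopropylsilyloxy)benzaldehyde
Conditions: iPr3SiCl, imidazole, DMF, 0 °C to rt
Reagents that add atoms: chlorotriisopropylsilane, CC(C)[Si](Cl)(C(C)C)C(C)C
Why: Imidazole-mediated O-silylation of a phenol is routine, and the bulky aryl silyl ether should withstand the amine/acid catalysis, LiN(iPr)2, iBu2AlH and organozinc steps ahead while leaving under fluoride at the end.

Step 2
Reactants: 2 3-methoxy-4-(triisopropylsilyloxy)benzaldehyde, 3 2-oxobutanoic acid
Product: 5 (5R)-3-hydroxy-5-[3-methoxy-4-(triisopropylsilyloxy)phenyl]-4-methylfuran-2(5H)-one, via hydroxy keto acid 4 (not isolated)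
Conditions: (R)-2-(pyrrolidin-2-yl)-1H-benzimidazole (20 mol %), CF3CO2H (20 mol %), 2 (3 equiv), 3 added over 24 h, THF, rt; then 1 M HCl, rt
Reagents that add atoms: none
Why: Amine-catalysed direct cross-aldol followed by lactonization (isotetronic acid annulation), the known reaction type for enolizable 2-oxo acids and non-enolizable aldehydes: the pyrrolidine nitrogen condenses with the ketone of 3 to an enamine, whose only possible nucleophilic carbon (the CH2 of the ethyl group, future C3) adds to the aldehyde carbon of 2 (future C2), and hydrolysis frees hydroxy keto acid 4. Acid work-up closes the single ring of the route: the C2 hydroxyl adds to the carboxylic acid carbon and water leaves (5-exo-trig acyl substitution, O1–C5 bond), and the lactone rests as its enol tautomer 5. The one stereocentre that survives, C2, is set by the catalyst, whose protonated benzimidazole hydrogen-bonds the aldehyde oxygen so that the (R)-catalyst presents the Si face of the aldehyde to the enamine; the second aldol centre (C3) turns sp2 in the enol and needs no control. Cross- over homo-aldol selectivity is needed and is secured by the substrates themselves, since 2 has no α-hydrogen and is used in excess while 3, the only donor, is kept at low concentration by slow addition. Enantiopurity is protected because lactonization and enolization take the adduct out of the retro-aldol equilibrium. The para-silyloxy aldehyde is a sluggish acceptor, so high concentration and a long reaction time are planned and unreacted 2 is recovered.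

Step 3
Reactants: 5 (5R)-3-hydroxy-5-[3-methoxy-4-(triisopropylsilyloxy)phenyl]-4-methylfuran-2(5H)-one
Product: 6 (5R)-3-(tert-butyldimethylsilyloxy)-5-[3-methoxy-4-(triisopropylsilyloxy)phenyl]-4-methylfuran-2(5H)-one
Conditions: tBuMe2SiOSO2CF3, 2,6-lutidine, CH2Cl2, −78 °C
Reagents that add atoms: tert-butyldimethylsilyl trifluoromethanesulfonate, CC(C)(C)[Si](C)(C)OS(=O)(=O)C(F)(F)F
Why: O-silylation of the acidic enol hydroxyl with a silyl triflate is fast at low temperature, and the weak hindered pyridine base should not remove the benzylic C2 hydrogen (which would give an achiral 2-silyloxyfuran), so the C2 configuration is kept.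

Step 4
Reactants: 6 (5R)-3-(tert-butyldimethylsilyloxy)-5-[3-methoxy-4-(triisopropylsilyloxy)phenyl]-4-methylfuran-2(5H)-one
Product: 7 (3S,4S,5S)-3-(tert-butyldimethylsilyloxy)-5-[3-methoxy-4-(triisopropylsilyloxy)phenyl]-4-methyldihydrofuran-2(3H)-one (silyloxy, methyl and aryl all cis)
Conditions: H2 (20 bar), Rh/Al2O3 (5 wt % rhodium metal), EtOAc, rt
Reagents that add atoms: none
Why: Heterogeneous catalytic hydrogenation should add both hydrogens syn from the ring face opposite the C2 aryl group, which sets C3 with its methyl cis to the aryl (C4 is set too but is planarized again in step 5), and rhodium metal on alumina is chosen because it saturates hindered alkenes with little hydrogenolysis of the benzylic C2–O1 bond.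

Step 5
Reactants: 7 (3S,4S,5S)-3-(tert-butyldimethylsilyloxy)-5-[3-methoxy-4-(triisopropylsilyloxy)phenyl]-4-methyldihydrofuran-2(3H)-one, 8 iodomethane
Product: 10 (3S,4S,5S)-3-(tert-butyldimethylsilyloxy)-5-[3-methoxy-4-(triisopropylsilyloxy)phenyl]-3,4-dimethyldihydrofuran-2(3H)-one, via lithium enolate 9 (not isolated)
Conditions: LiN(iPr)2, THF, −78 °C; then MeI, DMPU, −78 to −40 °C
Reagents that add atoms: none
Why: Lactone enolate C-alkylation: LiN(iPr)2 removes the C4 hydrogen to give planar enolate 9, whose upper face is screened by the adjacent C3 methyl and the C2 aryl, so iodomethane should enter from the lower face and leave the silyloxy group cis to both, creating the quaternary C4 in the required configuration.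

Step 6
Reactants: 10 (3S,4S,5S)-3-(tert-butyldimethylsilyloxy)-5-[3-methoxy-4-(triisopropylsilyloxy)phenyl]-3,4-dimethyldihydrofuran-2(3H)-one
Product: 11 (3S,4S,5S)-3-(tert-butyldimethylsilyloxy)-5-[3-methoxy-4-(triisopropylsilyloxy)phenyl]-3,4-dimethyltetrahydrofuran-2-ol (lactol, both anomers)
Conditions: iBu2AlH, CH2Cl2, −78 °C
Reagents that add atoms: none
Why: Half-reduction of a lactone with one equivalent of iBu2AlH at −78 °C should stop at the lactol because the tetrahedral aluminium hemiacetal, here next to the quaternary C4, does not collapse before work-up.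

Step 7
Reactants: 11 (3S,4S,5S)-3-(tert-butyldimethylsilyloxy)-5-[3-methoxy-4-(triisopropylsilyloxy)phenyl]-3,4-dimethyltetrahydrofuran-2-ol
Product: 12 (3S,4S,5S)-2-(benzenesulfonyl)-3-(tert-butyldimethylsilyloxy)-5-[3-methoxy-4-(triisopropylsilyloxy)phenyl]-3,4-dimethyltetrahydrofuran (both epimers at the sulfonyl carbon, which is C5 in the route labels)
Conditions: PhSO2H, CaCl2, CH2Cl2, rt
Reagents that add atoms: benzenesulfinic acid, OS(=O)c1ccccc1
Why: Condensation of a lactol with benzenesulfinic acid to the anomeric sulfone is a standard hemiacetal exchange that CaCl2 drives by binding the water formed, and the sulfone cannot lose sulfinic acid to a dihydrofuran because the neighbouring C4 bears no hydrogen.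

Step 8
Reactants: 13 4-bromo-2-methoxyphenol
Product: 14 (4-bromo-2-methoxyphenoxy)triisopropylsilane
Conditions: iPr3SiCl, imidazole, DMF, rt
Reagents that add atoms: chlorotriisopropylsilane, CC(C)[Si](Cl)(C(C)C)C(C)C
Why: The same imidazole-mediated phenol silylation as in step 1 gives an aryl bromide with no acidic hydrogen, ready for magnesium insertion.

Step 9
Reactants: 12 (3S,4S,5S)-2-(benzenesulfonyl)-3-(tert-butyldimethylsilyloxy)-5-[3-methoxy-4-(triisopropylsilyloxy)phenyl]-3,4-dimethyltetrahydrofuran, 14 (4-bromo-2-methoxyphenoxy)triisopropylsilane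
Product: 18 (2R,3S,4S,5S)-3-(tert-butyldimethylsilyloxy)-2,5-bis[3-methoxy-4-(triisopropylsilyloxy)phenyl]-3,4-dimethyltetrahydrofuran, via aryl Grignard 15 (not isolated), via arylzinc bromide 16 (not isolated), via oxocarbenium ion 17 (not isolated)
Conditions: Mg, THF, 40 °C; ZnBr2, THF, rt; then 12, THF, rt
Reagents that add atoms: none
Why: Organozinc substitution of an anomeric sulfone: the magnesium and zinc halides assist departure of benzenesulfinate to oxocarbenium ion 17, and arylzinc bromide 16 should add to C5 from the face opposite the C2 aryl, the C3 methyl and the C4 silyloxy group, which places the new aryl trans to all three as the target requires.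

Step 10
Reactants: 18 (2R,3S,4S,5S)-3-(tert-butyldimethylsilyloxy)-2,5-bis[3-methoxy-4-(triisopropylsilyloxy)phenyl]-3,4-dimethyltetrahydrofuran
Product: 19 (2R,3S,4S,5S)-2,5-bis(4-hydroxy-3-methoxyphenyl)-3,4-dimethyltetrahydrofuran-3-ol (CNP0234919.3)
Conditions: Bu4NF, AcOH, THF, 0 to 50 °C
Reagents that add atoms: none
Why: Fluoride-mediated desilylation should remove the two aryl silyl ethers at once and the hindered tertiary silyl ether on warming, while the acetic acid buffer keeps the freed phenols protonated so that no para-quinone methide can form by opening of the benzylic ether bonds and no stereocentre is disturbed.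

Compound list
1 | vanillin (4-hydroxy-3-methoxybenzaldehyde) | COc1cc(C=O)ccc1O | starting material
2 | 3-methoxy-4-(triisopropylsilyloxy)benzaldehyde | COc1cc(C=O)ccc1O[Si](C(C)C)(C(C)C)C(C)C | intermediate
3 | 2-oxobutanoic acid | CCC(=O)C(=O)O | starting material
4 | (4S)-4-hydroxy-4-[3-methoxy-4-(triisopropylsilyloxy)phenyl]-3-methyl-2-oxobutanoic acid (both C3 epimers; not isolated) | COc1cc([C@@H](O)C(C)C(=O)C(=O)O)ccc1O[Si](C(C)C)(C(C)C)C(C)C | intermediate
5 | (5R)-3-hydroxy-5-[3-methoxy-4-(triisopropylsilyloxy)phenyl]-4-methylfuran-2(5H)-one (isotetronic acid) | COc1cc([C@H]2OC(=O)C(O)=C2C)ccc1O[Si](C(C)C)(C(C)C)C(C)C | intermediate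
6 | (5R)-3-(tert-butyldimethylsilyloxy)-5-[3-methoxy-4-(triisopropylsilyloxy)phenyl]-4-methylfuran-2(5H)-one | COc1cc([C@H]2OC(=O)C(O[Si](C)(C)C(C)(C)C)=C2C)ccc1O[Si](C(C)C)(C(C)C)C(C)C | intermediate
7 | (3S,4S,5S)-3-(tert-butyldimethylsilyloxy)-5-[3-methoxy-4-(triisopropylsilyloxy)phenyl]-4-methyldihydrofuran-2(3H)-one (all-cis) | COc1cc([C@H]2OC(=O)[C@@H](O[Si](C)(C)C(C)(C)C)[C@H]2C)ccc1O[Si](C(C)C)(C(C)C)C(C)C | intermediate
8 | iodomethane | CI | starting material
9 | lithium enolate of lactone 7 (C4 planar; not isolated) | COc1cc([C@H]2OC(O[Li])=C(O[Si](C)(C)C(C)(C)C)[C@H]2C)ccc1O[Si](C(C)C)(C(C)C)C(C)C | intermediate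
10 | (3S,4S,5S)-3-(tert-butyldimethylsilyloxy)-5-[3-methoxy-4-(triisopropylsilyloxy)phenyl]-3,4-dimethyldihydrofuran-2(3H)-one (silyloxy cis to the neighbouring methyl and to the aryl) | COc1cc([C@H]2OC(=O)[C@@](C)(O[Si](C)(C)C(C)(C)C)[C@H]2C)ccc1O[Si](C(C)C)(C(C)C)C(C)C | intermediate
11 | (3S,4S,5S)-3-(tert-butyldimethylsilyloxy)-5-[3-methoxy-4-(triisopropylsilyloxy)phenyl]-3,4-dimethyltetrahydrofuran-2-ol (lactol, both anomers) | COc1cc([C@H]2OC(O)[C@@](C)(O[Si](C)(C)C(C)(C)C)[C@H]2C)ccc1O[Si](C(C)C)(C(C)C)C(C)C | intermediate
12 | (3S,4S,5S)-2-(benzenesulfonyl)-3-(tert-butyldimethylsilyloxy)-5-[3-methoxy-4-(triisopropylsilyloxy)phenyl]-3,4-dimethyltetrahydrofuran (both epimers at the sulfonyl carbon) | COc1cc([C@H]2OC(S(=O)(=O)c3ccccc3)[C@@](C)(O[Si](C)(C)C(C)(C)C)[C@H]2C)ccc1O[Si](C(C)C)(C(C)C)C(C)C | intermediate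
13 | 4-bromo-2-methoxyphenol | COc1cc(Br)ccc1O | starting material
14 | (4-bromo-2-methoxyphenoxy)triisopropylsilane | COc1cc(Br)ccc1O[Si](C(C)C)(C(C)C)C(C)C | intermediate
15 | [3-methoxy-4-(triisopropylsilyloxy)phenyl]magnesium bromide (not isolated) | COc1cc([Mg]Br)ccc1O[Si](C(C)C)(C(C)C)C(C)C | intermediate
16 | [3-methoxy-4-(triisopropylsilyloxy)phenyl]zinc bromide (not isolated) | COc1cc([Zn]Br)ccc1O[Si](C(C)C)(C(C)C)C(C)C | intermediate
17 | oxocarbenium ion O1=C5 formed from 12 by loss of benzenesulfinate (not isolated) | COc1cc([C@H]2[O+]=C[C@@](C)(O[Si](C)(C)C(C)(C)C)[C@H]2C)ccc1O[Si](C(C)C)(C(C)C)C(C)C | intermediate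
18 | (2R,3S,4S,5S)-3-(tert-butyldimethylsilyloxy)-2,5-bis[3-methoxy-4-(triisopropylsilyloxy)phenyl]-3,4-dimethyltetrahydrofuran | COc1cc([C@H]2O[C@H](c3ccc(O[Si](C(C)C)(C(C)C)C(C)C)c(OC)c3)[C@@](C)(O[Si](C)(C)C(C)(C)C)[C@H]2C)ccc1O[Si](C(C)C)(C(C)C)C(C)C | intermediate
19 | (2R,3S,4S,5S)-2,5-bis(4-hydroxy-3-methoxyphenyl)-3,4-dimethyltetrahydrofuran-3-ol (CNP0234919.3) | COc1cc([C@H]2O[C@H](c3ccc(O)c(OC)c3)[C@@](C)(O)[C@H]2C)ccc1O | target

Total step count: 10. Longest linear sequence: 9 steps (steps 1–7, 9 and 10); step 8 is a one-step side branch.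

Steps most likely to fail

Step 2. The enamine may add too slowly to the deactivated, electron-rich aldehyde, so that homo-aldol of the keto acid and an unselective background reaction cut both conversion and enantiopurity. The fallback gives up asymmetric induction at this stage and sets out from 2 and 3. They are condensed with achiral pyrrolidinium acetate under forcing conditions (DMSO, 40 °C, then 1 M HCl) to racemic isotetronic acid F1, which is silylated as in step 3 to racemic silyloxy butenolide F2. F2 is resolved by preparative chromatography on a chiral stationary phase (amylose tris(3,5-dimethylphenylcarbamate), CO2/iPrOH); the (R)-enantiomer is compound 6, where the route is rejoined, and the (S)-enantiomer F3 is set aside.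

Step 9. The arylzinc may attack the oxocarbenium ion on the face of the C4 silyloxy group (five-membered oxocarbenium ions with an α-alkoxy group often take nucleophiles cis to it), giving mainly the C5 epimer; ionization beside the quaternary C4 may also be slow.

Step 4. Hydrogen uptake at the hindered tetrasubstituted silyl enol ether may be slow enough that saturation of the electron-rich arene or hydrogenolysis of the benzylic C2–O1 bond competes. The fallback sets out from 5, which is acetylated (Ac2O, pyridine, 0 °C) to enol acetate F4, a smaller and more electron-poor alkene. Hydrogenation of F4 (H2 4 bar, Rh/Al2O3, EtOAc) from the face opposite the aryl should give the all-cis acetoxy lactone F5. Methanolysis (K2CO3, MeOH, 0 °C, then dilute acid to re-close any opened lactone) gives hydroxy lactone F6, and silylation (tBuMe2SiOSO2CF3, 2,6-lutidine, CH2Cl2) rejoins the route at compound 7. Any epimerization at C4 on this detour is harmless because C4 is planarized in step 5.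

Further compounds
F1 | step 2 | racemic 3-hydroxy-5-[3-methoxy-4-(triisopropylsilyloxy)phenyl]-4-methylfuran-2(5H)-one | COc1cc(C2OC(=O)C(O)=C2C)ccc1O[Si](C(C)C)(C(C)C)C(C)C
F2 | step 2 | racemic 3-(tert-butyldimethylsilyloxy)-5-[3-methoxy-4-(triisopropylsilyloxy)phenyl]-4-methylfuran-2(5H)-one | COc1cc(C2OC(=O)C(O[Si](C)(C)C(C)(C)C)=C2C)ccc1O[Si](C(C)C)(C(C)C)C(C)C
F3 | step 2 | (5S)-3-(tert-butyldimethylsilyloxy)-5-[3-methoxy-4-(triisopropylsilyloxy)phenyl]-4-methylfuran-2(5H)-one (unwanted enantiomer) | COc1cc([C@@H]2OC(=O)C(O[Si](C)(C)C(C)(C)C)=C2C)ccc1O[Si](C(C)C)(C(C)C)C(C)C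
F4 | step 4 | (5R)-3-acetoxy-5-[3-methoxy-4-(triisopropylsilyloxy)phenyl]-4-methylfuran-2(5H)-one | COc1cc([C@H]2OC(=O)C(OC(C)=O)=C2C)ccc1O[Si](C(C)C)(C(C)C)C(C)C
F5 | step 4 | (3S,4S,5S)-3-acetoxy-5-[3-methoxy-4-(triisopropylsilyloxy)phenyl]-4-methyldihydrofuran-2(3H)-one (all-cis) | COc1cc([C@H]2OC(=O)[C@@H](OC(C)=O)[C@H]2C)ccc1O[Si](C(C)C)(C(C)C)C(C)C
F6 | step 4 | (3S,4R,5S)-3-hydroxy-5-[3-methoxy-4-(triisopropylsilyloxy)phenyl]-4-methyldihydrofuran-2(3H)-one (all-cis) | COc1cc([C@H]2OC(=O)[C@@H](O)[C@H]2C)ccc1O[Si](C(C)C)(C(C)C)C(C)C
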